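**Retrosynthetic overview**
1. The α-methylene lactone is closed last: target 20 from γ-acyloxy enone 18 by intramolecular phosphonate Michael addition and Horner–Wadsworth–Emmons methylenation.
2. 18 comes from β,γ-enone 13 by vinylogous Rubottom γ-hydroxylation (C–O) and esterification.
3. Key bond: the C–O bond of the isovalerate. 13 comes from oxabicyclic ketone 11 and isovaleric acid by a rhodium-catalysed SN2′ ring opening that also resolves 11; the bridge oxygen becomes the tertiary alcohol.
4. 11 comes from furan ether 5 and 1,3-dichloroacetone by (4+3) cycloaddition (seven-membered ring formed first), then exo-face methylation.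
5. 5 comes from furan and crotonaldehyde.

Step 6 is written for the ligand antipode that opens the needed enantiomer of 11 and leaves the other unreacted.

Racemic compounds 7–11 are drawn as the enantiomer that leads to the target.

**Step 1**
Reactants: 1 furan; 2 (2E)-but-2-enal
Product: 5 tert-butyl{[(2E)-1-(furan-2-yl)but-2-en-1-yl]oxy}dimethylsilane (racemic), via 2-furyllithium 3 (not isolated), via lithium alkoxide 4 (not isolated)
Conditions: n-BuLi, THF, −78 → 0 °C; 2, −78 °C; TBSCl, DMF, DMAP (cat.), 0 °C → rt
Reagents that add atoms: tert-butyldimethylsilyl chloride, CC(C)(C)[Si](C)(C)Cl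
Why: α-Lithiation of furan and 1,2-addition of the organolithium to the enal (E geometry untouched), with silylation of the alkoxide in the same flask; the carbinol centre is racemic and is oxidised away in step 5.

**Step 2**
Reactants: 5 furan silyl ether; 6 1,3-dichloropropan-2-one
Product: 7 1-[(2E)-1-(tert-butyldimethylsilyloxy)but-2-en-1-yl]-2-chloro-8-oxabicyclo[3.2.1]oct-6-en-3-one (racemic; epimers at C2 and at the silyloxy carbon)
Conditions: 6 (3 equiv, slow addition), Et3N, CF3CH2OH, 0 °C → rt
Reagents that add atoms: none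
Why: (4+3) cycloaddition of an oxyallyl cation under Föhlisch conditions: the free CH2 terminus of the chloro-oxyallyl cation bonds first to the unsubstituted furan C5 and the chlorinated terminus closes on the substituted C2 (the "syn" regiochemistry expected for heteroatom-substituted oxyallyl cations with 2-substituted furans); the bridge fixes the two bridgeheads cis, and the chloride and carbinol centres are erased later.

**Step 3**
Reactants: 7 chloro ketone
Product: 9 rac-(1R,2R,5R)-1-[(2E)-1-(tert-butyldimethylsilyloxy)but-2-en-1-yl]-2-methyl-8-oxabicyclo[3.2.1]oct-6-en-3-one (methyl axial and cis to the bridge oxygen; both silyloxy-carbon epimers), via lithium enolate 8 (not isolated)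
Conditions: Me2CuLi, Et2O/THF, −78 → −50 °C; MeI, HMPA, −78 → −40 °C; NH4Cl (aq)
Reagents that add atoms: iodomethane, CI
Why: Reductive enolate generation from the α-halo ketone (halogen–copper exchange) places the enolate only at C2, and enolate alkylation occurs on the face of the oxygen bridge (axial attack, the other face is shielded by the C6=C7 bridge), which sets the methyl centre cis to the bridge oxygen as the target needs; the low temperature suppresses β-elimination of the bridge.

**Step 4**
Reactants: 9 silyl ether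
Product: 10 rac-(1R,2R,5R)-1-[(2E)-1-hydroxybut-2-en-1-yl]-2-methyl-8-oxabicyclo[3.2.1]oct-6-en-3-one (both carbinol epimers)
Conditions: HF·pyridine, pyridine/THF, 0 °C → rt
Reagents that add atoms: none
Why: Fluoride desilylation under buffered, non-basic conditions that neither open the β-alkoxy ketone nor epimerise the axial methyl centre.

**Step 5**
Reactants: 10 allylic alcohol
Product: 11 rac-(1R,2R,5R)-1-[(2E)-but-2-enoyl]-2-methyl-8-oxabicyclo[3.2.1]oct-6-en-3-one
Conditions: Dess–Martin periodinane, CH2Cl2, 0 °C → rt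
Reagents that add atoms: none
Why: Dess–Martin oxidation of the allylic alcohol to the E-enone under neutral conditions merges both carbinol epimers into one racemic ketone without touching C2.

**Step 6**
Reactants: 11 racemic oxabicyclic ketone; 12 3-methylbutanoic acid
Product: 13 (1S,2S,3R)-2-[(2E)-but-2-enoyl]-2-hydroxy-3-methyl-4-oxocyclohept-6-en-1-yl 3-methylbutanoate (ester trans to the tertiary OH; methyl cis to OH)
Conditions: 12 (0.55 equiv), Et3N (0.55 equiv), [Rh(cod)Cl]2 (2.5 mol %), Josiphos ligand 1-[2-(diphenylphosphino)ferrocenyl]ethyldi-tert-butylphosphine (6 mol %, antipode giving (1S,2S,3R)-13), THF, 60 °C, stopped near 50 % conversion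
Reagents that add atoms: none
Why: Proposed new method: rhodium-catalysed, enantiomer-selective SN2′ ring opening of a bridgehead-acylated 8-oxabicyclo[3.2.1]oct-6-en-3-one by a carboxylate — monovalent rhodium on the exo face inserts into the C5–O bridge bond (the C1–O bond is disfavoured because the adjacent acyl group destabilises positive charge and C1 is fully substituted) to give a trivalent rhodium allyl alkoxide, and isovalerate attacks the allyl terminus C7 anti to rhodium, so the new C–O bond is trans to the tertiary hydroxyl that was the bridge oxygen; the chiral diphosphine, which in meso substrates selects one of the two bridge C–O bonds, matches the allowed C5–O bond in only the (1R,2R,5R) enantiomer (kinetic resolution, at most 50 % yield); the closest known reaction type is the rhodium-catalysed asymmetric ring opening of oxabenzonorbornadienes with alcohols, phenols, amines and carboxylates, not yet shown on a non-benzo keto-oxabicycle with a quaternary acyl bridgehead or as a resolution.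

**Step 7**
Reactants: 13 β,γ-unsaturated ketone
Product: 16 (1S,2S,3R,7R)-2-[(2E)-but-2-enoyl]-2,7-dihydroxy-3-methyl-4-oxocyclohept-5-en-1-yl 3-methylbutanoate, via bis-silyl dienol ether 14 (not isolated), via bis-silyl ether 15 (not isolated)
Conditions: TMSOTf (2.4 equiv), Et3N, CH2Cl2, −78 → −40 °C; DMDO in acetone, −78 → −40 °C; HF·pyridine, THF, 0 °C
Reagents that add atoms: dimethyldioxirane, CC1(C)OO1
Why: Vinylogous Rubottom oxidation: soft enolisation at the doubly activated methylene between ketone and alkene gives the 1-silyloxy-1,3-diene (the tertiary OH is silylated at the same time), whose terminal carbon takes oxygen from the dioxirane on the face anti to the neighbouring isovalerate, giving the γ-hydroxy enone with the new C–O bond cis to the tertiary oxygen; fluoride then removes both silyl groups.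

**Step 8**
Reactants: 16 diol; 17 (diethoxyphosphoryl)acetic acid
Product: 18 (1S,2S,3R,7R)-2-[(2E)-but-2-enoyl]-7-{[(diethoxyphosphoryl)acetyl]oxy}-2-hydroxy-3-methyl-4-oxocyclohept-5-en-1-yl 3-methylbutanoate
Conditions: DCC, DMAP (cat.), CH2Cl2, 0 °C
Reagents that add atoms: none
Why: Steglich esterification, selective for the secondary allylic hydroxyl over the hindered tertiary α-ketol hydroxyl.

**Step 9**
Reactants: 18 phosphonoacetate
Product: 20 (3aS,6R,7S,8S,8aR)-7-[(2E)-but-2-enoyl]-7-hydroxy-6-methyl-3-methylidene-2,5-dioxooctahydro-2H-cyclohepta[b]furan-8-yl 3-methylbutanoate (CNP0283951.1), via phosphono lactone 19 (not isolated)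
Conditions: Cs2CO3, MeCN, 0 °C; 37 % aq. CH2O, 0 °C → rt
Reagents that add atoms: formaldehyde, C=O
Why: Intramolecular Michael addition of the phosphonate carbanion to the enone (5-exo, delivered from the face of the tethering oxygen, so the lactone is cis-fused and the ring-fusion carbon is set), then Horner–Wadsworth–Emmons methylenation; weak carbonate base at 0 °C is chosen to spare the β-ketol, the isovalerate and the methyl-bearing α-centre.

**Compound list**
1 | furan | c1ccoc1 | starting material
2 | (2E)-but-2-enal | C/C=C/C=O | starting material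
3 | 2-furyllithium | [Li]c1ccco1 | intermediate
4 | lithium (2E)-1-(furan-2-yl)but-2-en-1-olate (racemic) | [Li]OC(/C=C/C)c1ccco1 | intermediate
5 | tert-butyl{[(2E)-1-(furan-2-yl)but-2-en-1-yl]oxy}dimethylsilane (racemic) | C/C=C/C(O[Si](C)(C)C(C)(C)C)c1ccco1 | intermediate
6 | 1,3-dichloropropan-2-one | ClCC(=O)CCl | starting material
7 | 1-[(2E)-1-(tert-butyldimethylsilyloxy)but-2-en-1-yl]-2-chloro-8-oxabicyclo[3.2.1]oct-6-en-3-one (racemic, epimer mixture at C2 and the silyloxy carbon) | C/C=C/C(O[Si](C)(C)C(C)(C)C)[C@]12C=C[C@H](O1)CC(=O)C2Cl | intermediate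
8 | lithium C2=C3 enolate of the dechlorinated ketone | C/C=C/C(O[Si](C)(C)C(C)(C)C)[C@]12C=C[C@H](O1)CC(O[Li])=C2 | intermediate
9 | rac-(1R,2R,5R)-1-[(2E)-1-(tert-butyldimethylsilyloxy)but-2-en-1-yl]-2-methyl-8-oxabicyclo[3.2.1]oct-6-en-3-one (methyl cis to bridge O) | C/C=C/C(O[Si](C)(C)C(C)(C)C)[C@]12C=C[C@H](O1)CC(=O)[C@@H]2C | intermediate
10 | rac-(1R,2R,5R)-1-[(2E)-1-hydroxybut-2-en-1-yl]-2-methyl-8-oxabicyclo[3.2.1]oct-6-en-3-one | C/C=C/C(O)[C@]12C=C[C@H](O1)CC(=O)[C@@H]2C | intermediate
11 | rac-(1R,2R,5R)-1-[(2E)-but-2-enoyl]-2-methyl-8-oxabicyclo[3.2.1]oct-6-en-3-one | C/C=C/C(=O)[C@]12C=C[C@H](O1)CC(=O)[C@@H]2C | intermediate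
12 | 3-methylbutanoic acid | CC(C)CC(=O)O | starting material
13 | (1S,2S,3R)-2-[(2E)-but-2-enoyl]-2-hydroxy-3-methyl-4-oxocyclohept-6-en-1-yl 3-methylbutanoate | C1=CCC(=O)[C@H](C)[C@@](O)(C(=O)/C=C/C)[C@H]1OC(=O)CC(C)C | intermediate
14 | bis(trimethylsilyl) dienol ether of 13 (4-silyloxy-4,6-diene, tertiary O-silyl; configuration as 13) | C1=CC=C(O[Si](C)(C)C)[C@H](C)[C@@](O[Si](C)(C)C)(C(=O)/C=C/C)[C@H]1OC(=O)CC(C)C | intermediate
15 | bis(trimethylsilyl) ether of 16 | C[Si](C)(C)O[C@@H]1C=CC(=O)[C@H](C)[C@@](O[Si](C)(C)C)(C(=O)/C=C/C)[C@H]1OC(=O)CC(C)C | intermediate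
16 | (1S,2S,3R,7R)-2-[(2E)-but-2-enoyl]-2,7-dihydroxy-3-methyl-4-oxocyclohept-5-en-1-yl 3-methylbutanoate | O[C@@H]1C=CC(=O)[C@H](C)[C@@](O)(C(=O)/C=C/C)[C@H]1OC(=O)CC(C)C | intermediate
17 | (diethoxyphosphoryl)acetic acid | CCOP(=O)(OCC)CC(=O)O | starting material
18 | (1S,2S,3R,7R)-2-[(2E)-but-2-enoyl]-7-{[(diethoxyphosphoryl)acetyl]oxy}-2-hydroxy-3-methyl-4-oxocyclohept-5-en-1-yl 3-methylbutanoate | CCOP(=O)(OCC)CC(=O)O[C@@H]1C=CC(=O)[C@H](C)[C@@](O)(C(=O)/C=C/C)[C@H]1OC(=O)CC(C)C | intermediate
19 | cis-fused 3-(diethoxyphosphoryl) lactone (ring stereocentres as target; mixture at the phosphonate carbon) | CCOP(=O)(OCC)C1C(=O)O[C@@H]2[C@H]1CC(=O)[C@H](C)[C@@](O)(C(=O)/C=C/C)[C@H]2OC(=O)CC(C)C | intermediate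
20 | (3aS,6R,7S,8S,8aR)-7-[(2E)-but-2-enoyl]-7-hydroxy-6-methyl-3-methylidene-2,5-dioxooctahydro-2H-cyclohepta[b]furan-8-yl 3-methylbutanoate | C=C1C(=O)O[C@@H]2[C@H]1CC(=O)[C@H](C)[C@@](O)(C(=O)/C=C/C)[C@H]2OC(=O)CC(C)C | target

**Totals and risks**
Total steps: 9. Longest linear sequence: 9 (from furan).

Step 6 (the new ring opening; regiochemistry at a carbon next to a quaternary centre and the resolution may both fall short). Fallback with known chemistry only, setting out from 11 and coming back at 18: racemic 11 is resolved by preparative chiral SFC to its (1R,2R,5R) enantiomer. TMSOTf/Et3N then opens the bridge by β-elimination (enolisation at the free C4 methylene, loss of the C5–O bond) to silyloxy dienone F3. OsO4 (cat.)/NMO dihydroxylates the γ,δ-alkene anti to the allylic silyloxy group to diol F4. A Mitsunobu reaction (PPh3, DIAD) with 17 inverts the less hindered allylic hydroxyl to phosphonoacetate F5. Isovaleryl chloride/pyridine/DMAP acylates the remaining hydroxyl to diester silyl ether F6, and HF·pyridine removes the silyl group to give 18.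

Step 3 (the bicyclic enolate may β-eliminate the bridge before it is methylated, or the chloro ketone may be reduced too slowly). Fallback setting out from 7 and coming back at 10, with no free enolate: Zn dust/TMSCl reductive silylation gives the regiodefined silyl enol ether F1. Et2Zn/CH2I2 cyclopropanation on the face of the oxygen bridge gives siloxycyclopropane F2. p-TsOH in MeOH opens the cyclopropanol at the C3–CH2 bond to the α-methyl ketone (the C2 centre is not touched, so the methyl stays cis to the bridge oxygen) and cleaves the silyl ether, giving 10 directly.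

Step 7 (site and face selectivity of the dienol ether oxidation, and possible enol silylation of the crotonoyl group). Fallback setting out from 13 and coming back at 16, without any enolisation: a Schenck ene reaction with singlet oxygen (O2, tetraphenylporphyrin, hν, CH2Cl2, 0 °C) removes a hydrogen from the methylene next to the ketone and delivers oxygen to the alkene carbon next to the isovalerate-bearing carbon, anti to that ester, to give γ-hydroperoxy enone hydroperoxide F7. Me2S then reduces it to 16.

**Further compounds**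
F1 | step 3 | 1-[(2E)-1-(tert-butyldimethylsilyloxy)but-2-en-1-yl]-3-(trimethylsilyloxy)-8-oxabicyclo[3.2.1]octa-2,6-diene (racemic) | C/C=C/C(O[Si](C)(C)C(C)(C)C)[C@]12C=C[C@H](O1)CC(O[Si](C)(C)C)=C2
F2 | step 3 | C2–C3 cyclopropane of F1 with the CH2 on the face of the oxygen bridge (racemic) | C/C=C/C(O[Si](C)(C)C(C)(C)C)[C@]12C=C[C@H](O1)C[C@]3(O[Si](C)(C)C)C[C@H]23
F3 | step 6 | 6-[(2E)-but-2-enoyl]-7-methyl-6-(trimethylsilyloxy)cyclohepta-2,4-dien-1-one (configuration as 11) | C1=CC=CC(=O)[C@H](C)[C@@]1(O[Si](C)(C)C)C(=O)/C=C/C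
F4 | step 6 | 6-[(2E)-but-2-enoyl]-4,5-dihydroxy-7-methyl-6-(trimethylsilyloxy)cyclohept-2-en-1-one (both hydroxyls trans to the silyloxy group) | O[C@H]1C=CC(=O)[C@H](C)[C@@](O[Si](C)(C)C)(C(=O)/C=C/C)[C@H]1O
F5 | step 6 | 4-O-[(diethoxyphosphoryl)acetyl] derivative of F4 with inverted C4 | CCOP(=O)(OCC)CC(=O)O[C@@H]1C=CC(=O)[C@H](C)[C@@](O[Si](C)(C)C)(C(=O)/C=C/C)[C@H]1O
F6 | step 6 | trimethylsilyl ether of 18 | CCOP(=O)(OCC)CC(=O)O[C@@H]1C=CC(=O)[C@H](C)[C@@](O[Si](C)(C)C)(C(=O)/C=C/C)[C@H]1OC(=O)CC(C)C
F7 | step 7 | 7-hydroperoxy analogue of 16 | OO[C@@H]1C=CC(=O)[C@H](C)[C@@](O)(C(=O)/C=C/C)[C@H]1OC(=O)CC(C)C
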